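**Plan**

- Retrosynthetic cuts, in order: (a) the exocyclic enone C=C, by aldol–dehydration of a ring-bound acetyl group with 6,6-dimethyl-2H-pyran-2,5(6H)-dione, which comes from Achmatowicz dearomatisation of a furyl carbinol; (b) the methyl glycidate and the furyl ketone, folded back into an epoxy δ-lactone (a temporary ring, the ring D lactone of limonoids), whose C=C is cut by intramolecular Horner–Wadsworth–Emmons olefination; (c) the two exocyclic C–C bonds at the α-quaternary carbons of a 2,6-dimethylcyclohexanone (aldols with furan-3-carbaldehyde and acetaldehyde); (d) the ring bond between the carbinol-bearing CH and the adjacent methyl-bearing carbon.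
- Enabling feature: in the cyclohexane the CH that carries CH(OH)CH3 is bonded to the carbon alpha to the spiro-epoxide carbon (a masked ring ketone), and the hydroxyl sits one carbon outside the ring. This γ-hydroxy ketone pattern is the retron of a 6-exo opening of a cis-2,3-epoxide by a ketone enolate.
- Forward: epoxy iodide + allyl β-keto ester → acyclic epoxy ketone → cyclohexanone (the only carbocycle) → enone (ester helper expelled) → reductive aldol and α'-aldol build both quaternary carbons → lactone ring → epoxide → lactone opened and carbinols oxidised → pyranone side chain last.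
- Stereochemistry: one catalytic asymmetric epoxidation of (Z)-pent-3-en-1-ol sets the ring CH and the carbinol. The other four centres are relayed: both quaternary carbons by axial/anti attack on ring enolates, the spiro carbon and epoxide CH by face-selective nucleophilic epoxidation of the lactone, whose ring also holds the ester carbon cis to the furyl-bearing carbon.

Key step: step 6

Assumption (remark on the chemistry): centres that are erased later (the ester-bearing carbon of 8–11, the furyl carbinol carbon made in step 9, the acetoxyethyl carbon made in step 10, the tertiary carbinol of 34) are carried as epimer mixtures and are left undefined in names and SMILES. TBSO = tert-butyldimethylsilyloxy.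

**Route**

Step 1
Reactants: 1 pentan-3-one; 2 diallyl carbonate
Product: 3 allyl 2-methyl-3-oxopentanoate (racemic)
Conditions: NaH (2.2 equiv), THF, reflux; aqueous work-up
Reagents that add atoms: none
Why: Claisen-type C-acylation of the ketone sodium enolate by the carbonate, driven by deprotonation of the β-keto ester formed; the new centre is racemic and is erased later.

Step 2
Reactants: 4 pent-3-yn-1-ol
Product: 5 (Z)-pent-3-en-1-ol
Conditions: H2 (1 atm), Pd/CaCO3 poisoned with Pb(OAc)2 (Lindlar catalyst), quinoline, EtOAc, rt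
Reagents that add atoms: none
Why: Lindlar semihydrogenation adds hydrogen syn to the alkyne and should stop at the Z alkene.

Step 3
Reactants: 5 (Z)-pent-3-en-1-ol
Product: 6 2-[(2S,3R)-3-methyloxiran-2-yl]ethan-1-ol (cis-epoxide)
Conditions: VO(OiPr)3 (2 mol%), chiral C2-symmetric bis-hydroxamic acid ligand of the N,N'-dihydroxy-N,N'-diacyl-trans-cyclohexane-1,2-diamine type (4 mol%, antipode chosen for the (2S,3R) epoxide), cumene hydroperoxide, toluene, 0 °C to rt
Reagents that add atoms: cumene hydroperoxide CC(C)(OO)c1ccccc1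
Why: Hydroxyl-directed catalytic asymmetric epoxidation of a homoallylic alcohol by a chiral vanadium peroxo complex; syn oxygen transfer keeps the cis geometry and the ligand antipode selects the alkene face, which fixes both epoxide carbons.

Step 4
Reactants: 6 2-[(2S,3R)-3-methyloxiran-2-yl]ethan-1-ol
Product: 7 (2S,3R)-2-(2-iodoethyl)-3-methyloxirane
Conditions: I2, PPh3, imidazole, CH2Cl2, 0 °C
Reagents that add atoms: iodine II
Why: Appel iodination of the primary alcohol by SN2 displacement of the oxyphosphonium group; the imidazole buffer should spare the epoxide, and no stereocentre is involved.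

Step 5
Reactants: 3 allyl 2-methyl-3-oxopentanoate; 7 (2S,3R)-2-(2-iodoethyl)-3-methyloxirane
Product: 8 allyl 2-methyl-2-{2-[(2S,3R)-3-methyloxiran-2-yl]ethyl}-3-oxopentanoate (both C-2 epimers)
Conditions: Cs2CO3, DMF, rt to 40 °C
Reagents that add atoms: none
Why: C-alkylation of the stabilised β-keto ester enolate by the primary iodide (SN2) joins the fragments and makes the α-carbon quaternary; the new centre is not controlled and is erased in step 8.

Step 6
Reactants: 8 allyl 2-methyl-2-{2-[(2S,3R)-3-methyloxiran-2-yl]ethyl}-3-oxopentanoate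
Product: 10 allyl (3R,4S)-4-[(1R)-1-hydroxyethyl]-1,3-dimethyl-2-oxocyclohexane-1-carboxylate (both C-1 epimers), via lithium enolate 9 (not isolated)
Conditions: LiN(SiMe3)2 (1.1 equiv), THF–toluene, −78 °C; Sc(OTf)3 (0.1 equiv), −78 to 0 °C; H2O
Reagents that add atoms: none
Why: LiN(SiMe3)2 can deprotonate only the CH2 of the ethyl ketone, because the other α-carbon is the quaternary ester-bearing helper carbon, and the lithium enolate 9 attacks the nearer carbon of the Sc(OTf)3-activated epoxide from the back side (intramolecular SN2 epoxide opening) to give the lithium alkoxide of 10. The closest known reaction type is the Lewis-acid-assisted intramolecular addition of ketone enolates to epoxides that gives γ-hydroxy ketones, the carbonyl counterpart of the epoxynitrile cyclisation. The single ring closed is the cyclohexanone, in the 6-(enolendo)-exo-tet mode. The ring CH (C-4) is set by inversion at the attacked epoxide carbon and the carbinol carbon by retention, since its C–O bond is never broken, so the cis-epoxide is translated into the (4S,1'R) pair; the adjacent methyl-bearing carbon (C-3) should settle under thermodynamic control, by alkoxide/enolate proton exchange, in the trans diequatorial arrangement. The step needs 6-exo instead of 7-endo attack, secured by the collinear SN2 geometry that only the six-membered transition state allows, and C- instead of O-alkylation, favoured by the lithium counter-ion in a weakly polar medium with Lewis-acid activation of the epoxide. The site of enolisation, which an unblocked ketone would not guarantee, is secured by the allyl ester group that is removed in step 8.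

Step 7
Reactants: 10 allyl (3R,4S)-4-[(1R)-1-hydroxyethyl]-1,3-dimethyl-2-oxocyclohexane-1-carboxylate
Product: 11 allyl (3R,4S)-4-[(1R)-1-(TBSO)ethyl]-1,3-dimethyl-2-oxocyclohexane-1-carboxylate (both C-1 epimers)
Conditions: TBSCl, imidazole, DMF, rt
Reagents that add atoms: tert-butyldimethylsilyl chloride CC(C)(C)[Si](C)(C)Cl
Why: Standard silylation of the secondary alcohol, which also prevents hemiketal formation and retro-Claisen attack on the ring ketone.

Step 8
Reactants: 11 allyl (3R,4S)-4-[(1R)-1-(TBSO)ethyl]-1,3-dimethyl-2-oxocyclohexane-1-carboxylate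
Product: 12 (5S,6R)-5-[(1R)-1-(TBSO)ethyl]-2,6-dimethylcyclohex-2-en-1-one
Conditions: Pd(OAc)2 (5 mol%), dppe (5 mol%), MeCN, 80 °C; then DBU (cat.), CH2Cl2, rt
Reagents that add atoms: none
Why: Tsuji decarboxylation–dehydrogenation: oxidative addition of the allyl ester to zerovalent palladium (formed in situ), loss of CO2 and β-hydride elimination of the palladium enolate toward the ring CH2 give the 2-methyl enone and propene. Both C-1 epimers converge, and DBU should equilibrate the 6-methyl to the trans (diequatorial) isomer.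

Step 9
Reactants: 12 (5S,6R)-5-[(1R)-1-(TBSO)ethyl]-2,6-dimethylcyclohex-2-en-1-one; 13 furan-3-carbaldehyde
Product: 16 (2S,5S,6R)-5-[(1R)-1-(TBSO)ethyl]-2-[furan-3-yl(triethylsilyloxy)methyl]-2,6-dimethylcyclohexan-1-one (epimers at the furyl carbinol carbon), via lithium enolate 14 (not isolated), via lithium aldolate 15 (not isolated)
Conditions: LiBH(s-Bu)3 (L-Selectride, 1.05 equiv), THF, −78 °C; 13, −78 °C; TESOTf, −78 to −40 °C
Reagents that add atoms: triethylsilyl trifluoromethanesulfonate CC[Si](CC)(CC)OS(=O)(=O)C(F)(F)F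
Why: Conjugate reduction–aldol: 1,4-hydride addition gives the enolate regiospecifically at C-2, and the aldehyde should add by axial attack on the face cis to the axial C-6 hydrogen (trans to the equatorial 6-methyl), which sets the quaternary C-2 with its methyl cis to the 6-methyl. Silyl triflate traps the aldolate before retro-aldol can occur.

Step 10
Reactants: 16 (2S,5S,6R)-5-[(1R)-1-(TBSO)ethyl]-2-[furan-3-yl(triethylsilyloxy)methyl]-2,6-dimethylcyclohexan-1-one; 17 acetaldehyde
Product: 20 (2S,3S,6S)-2-(1-acetoxyethyl)-3-[(1R)-1-(TBSO)ethyl]-6-[furan-3-yl(triethylsilyloxy)methyl]-2,6-dimethylcyclohexan-1-one (epimers at both carbinol carbons), via lithium enolate 18 (not isolated), via lithium aldolate 19 (not isolated)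
Conditions: LiN(i-Pr)2 (1.2 equiv), THF, −78 to 0 °C; 17 (excess), −78 °C; Ac2O, −78 to 0 °C
Reagents that add atoms: acetic anhydride CC(=O)OC(C)=O
Why: Only the remaining methyl-bearing α-carbon can be enolised; aldol addition of the tetrasubstituted enolate should occur anti to the neighbouring CH(OTBS)CH3 group (held pseudoaxial by A(1,2) strain with the enolate methyl), which sets the second quaternary carbon with the two-carbon arm trans to that side chain. The aldolate is trapped as the acetate.

Step 11
Reactants: 20 (2S,3S,6S)-2-(1-acetoxyethyl)-3-[(1R)-1-(TBSO)ethyl]-6-[furan-3-yl(triethylsilyloxy)methyl]-2,6-dimethylcyclohexan-1-one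
Product: 21 (2S,3S,6S)-2-(1-acetoxyethyl)-3-[(1R)-1-(TBSO)ethyl]-6-[furan-3-yl(hydroxy)methyl]-2,6-dimethylcyclohexan-1-one
Conditions: PPTS (cat.), MeOH–CH2Cl2, 0 °C
Reagents that add atoms: none
Why: Acid-catalysed methanolysis removes the triethylsilyl ether, which is far more labile than the TBS ether; the acetate is inert and acidic conditions avoid retro-aldol.

Step 12
Reactants: 21 (2S,3S,6S)-2-(1-acetoxyethyl)-3-[(1R)-1-(TBSO)ethyl]-6-[furan-3-yl(hydroxy)methyl]-2,6-dimethylcyclohexan-1-one; 22 2-(diethoxyphosphoryl)acetic acid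
Product: 23 (2S,3S,6S)-2-(1-acetoxyethyl)-3-[(1R)-1-(TBSO)ethyl]-6-{[2-(diethoxyphosphoryl)acetoxy](furan-3-yl)methyl}-2,6-dimethylcyclohexan-1-one
Conditions: DCC, DMAP (cat.), CH2Cl2, 0 °C to rt
Reagents that add atoms: none
Why: Steglich esterification; the phosphonoacetic acid is known to acylate hindered secondary alcohols under carbodiimide activation.

Step 13
Reactants: 23 (2S,3S,6S)-2-(1-acetoxyethyl)-3-[(1R)-1-(TBSO)ethyl]-6-{[2-(diethoxyphosphoryl)acetoxy](furan-3-yl)methyl}-2,6-dimethylcyclohexan-1-one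
Product: 24 (5R,6S,8aR)-5-(1-acetoxyethyl)-6-[(1R)-1-(TBSO)ethyl]-1-(furan-3-yl)-5,8a-dimethyl-1,5,6,7,8,8a-hexahydro-3H-isochromen-3-one
Conditions: NaH (1.2 equiv), THF, 0 °C to reflux
Reagents that add atoms: none
Why: Intramolecular Horner–Wadsworth–Emmons olefination: the phosphonate carbanion adds to the ring ketone through a six-membered ring closure and phosphate elimination gives the unsaturated δ-lactone. The ring fixes the alkene geometry, with the ester carbon cis to the furyl-bearing quaternary carbon.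

Step 14
Reactants: 24 (5R,6S,8aR)-5-(1-acetoxyethyl)-6-[(1R)-1-(TBSO)ethyl]-1-(furan-3-yl)-5,8a-dimethyl-1,5,6,7,8,8a-hexahydro-3H-isochromen-3-one
Product: 25 the 4,4a-epoxide of 24, (4S,4aR,5S,6S,8aS), epoxide oxygen anti to the 8a-methyl
Conditions: t-BuOOH (anhydrous, in decane), benzyltrimethylammonium hydroxide (Triton B, cat.), THF, 0 °C to rt
Reagents that add atoms: tert-butyl hydroperoxide CC(C)(C)OO
Why: Weitz–Scheffer nucleophilic epoxidation: the peroxide anion should add to the β-carbon from the face opposite the angular 8a-methyl and the pseudoaxial 1-acetoxyethyl group, and the enolate closes on the same face, so the spiro carbon and the epoxide CH arise together, as in limonoid ring D lactones. The nucleophilic oxidant leaves the furan untouched.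

Step 15
Reactants: 25 the 4,4a-epoxide of 24
Product: 27 methyl (2S,3R,4S,5S,8S)-5-[(1R)-1-(TBSO)ethyl]-8-[furan-3-yl(hydroxy)methyl]-4-(1-hydroxyethyl)-4,8-dimethyl-1-oxaspiro[2.5]octane-2-carboxylate, via lithium carboxylate 26 (not isolated)
Conditions: LiOH, THF–MeOH–H2O, 0 °C to rt; evaporate; MeI, DMF, rt
Reagents that add atoms: lithium hydroxide [Li+].[OH-]; iodomethane CI
Why: Saponification opens the δ-lactone and cleaves the acetate; O-alkylation of the carboxylate by iodomethane under neutral conditions gives the methyl ester without passing through the free hydroxy acid, which would relactonise. No stereocentre is touched.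

Step 16
Reactants: 27 methyl (2S,3R,4S,5S,8S)-5-[(1R)-1-(TBSO)ethyl]-8-[furan-3-yl(hydroxy)methyl]-4-(1-hydroxyethyl)-4,8-dimethyl-1-oxaspiro[2.5]octane-2-carboxylate
Product: 28 methyl (2S,3R,4R,5S,8R)-4-acetyl-5-[(1R)-1-(TBSO)ethyl]-8-(furan-3-carbonyl)-4,8-dimethyl-1-oxaspiro[2.5]octane-2-carboxylate
Conditions: Dess–Martin periodinane (3 equiv), pyridine, CH2Cl2, 0 °C to rt
Reagents that add atoms: none
Why: Dess–Martin oxidation of both hindered secondary carbinols gives the furyl ketone and the acetyl group and erases the two undefined centres; it is done at once so that the hydroxy ester cannot relactonise.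

Step 17
Reactants: 29 1-(furan-2-yl)ethan-1-one
Product: 30 2-(furan-2-yl)propan-2-ol
Conditions: MeMgBr, Et2O, 0 °C; aqueous work-up
Reagents that add atoms: methylmagnesium bromide C[Mg]Br
Why: Grignard addition to the ketone; no stereocentre.

Step 18
Reactants: 30 2-(furan-2-yl)propan-2-ol
Product: 31 6-hydroxy-2,2-dimethyl-2H-pyran-3(6H)-one (racemic lactol)
Conditions: N-bromosuccinimide, NaHCO3, THF–H2O, 0 °C
Reagents that add atoms: water O
Why: Achmatowicz rearrangement: oxidative dearomatisation of the furan, ring opening to the ene-dione and recyclisation of the tertiary alcohol give the pyranone lactol.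

Step 19
Reactants: 31 6-hydroxy-2,2-dimethyl-2H-pyran-3(6H)-one
Product: 32 6,6-dimethyl-2H-pyran-2,5(6H)-dione
Conditions: TEMPO (cat.), PhI(OAc)2, CH2Cl2, rt
Reagents that add atoms: none
Why: Oxoammonium oxidation of the lactol to the lactone gives the non-enolisable ene-dione.

Step 20
Reactants: 28 methyl (2S,3R,4R,5S,8R)-4-acetyl-5-[(1R)-1-(TBSO)ethyl]-8-(furan-3-carbonyl)-4,8-dimethyl-1-oxaspiro[2.5]octane-2-carboxylate; 32 6,6-dimethyl-2H-pyran-2,5(6H)-dione
Product: 34 methyl (2S,3R,4R,5S,8R)-5-[(1R)-1-(TBSO)ethyl]-8-(furan-3-carbonyl)-4-[2-(3-hydroxy-2,2-dimethyl-6-oxo-3,6-dihydro-2H-pyran-3-yl)acetyl]-4,8-dimethyl-1-oxaspiro[2.5]octane-2-carboxylate (epimers at the new carbinol), via lithium enolate 33 (not isolated)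
Conditions: LiN(i-Pr)2 (1.05 equiv), THF, −78 °C; 32, −78 °C; AcOH, −78 °C
Reagents that add atoms: none
Why: The acetyl methyl is the only enolisable position (both other ketone α-carbons are quaternary); the kinetic lithium enolate should add 1,2 to the ketone carbonyl of the non-enolisable ene-dione at low temperature (aldol addition). The new centre is lost in the next step.

Step 21
Reactants: 34 the aldol adduct of step 20
Product: 35 methyl (2S,3R,4R,5S,8R)-5-[(1R)-1-(TBSO)ethyl]-4-[(2E)-2-(2,2-dimethyl-6-oxo-2H-pyran-3(6H)-ylidene)acetyl]-8-(furan-3-carbonyl)-4,8-dimethyl-1-oxaspiro[2.5]octane-2-carboxylate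
Conditions: Burgess reagent, toluene, 50 °C
Reagents that add atoms: none
Why: Burgess dehydration of the tertiary alcohol by syn elimination; the only β-hydrogens are on the CH2 alpha to the ketone, so the exocyclic conjugated enone must form. The E isomer (acyl away from the gem-dimethyl carbon) is expected to be favoured thermodynamically.

Step 22
Reactants: 35 the TBS ether of the target
Product: 36 methyl (2S,3R,4R,5S,8R)-4-[(2E)-2-(2,2-dimethyl-6-oxo-2H-pyran-3(6H)-ylidene)acetyl]-8-(furan-3-carbonyl)-5-[(1R)-1-hydroxyethyl]-4,8-dimethyl-1-oxaspiro[2.5]octane-2-carboxylate (CNP0293135.1)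
Conditions: HF·pyridine, pyridine, THF, 0 °C to rt
Reagents that add atoms: none
Why: Fluoride cleavage of the silyl ether under buffered conditions that the epoxide, both lactone and ester groups and the dienone should tolerate; no stereocentre is touched.

**Compound list**

1 | pentan-3-one | CCC(=O)CC | starting material
2 | diallyl carbonate | C=CCOC(=O)OCC=C | starting material
3 | allyl 2-methyl-3-oxopentanoate | CCC(=O)C(C)C(=O)OCC=C | intermediate
4 | pent-3-yn-1-ol | CC#CCCO | starting material
5 | (Z)-pent-3-en-1-ol | C/C=C\CCO | intermediate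
6 | 2-[(2S,3R)-3-methyloxiran-2-yl]ethan-1-ol | OCC[C@@H]1O[C@@H]1C | intermediate
7 | (2S,3R)-2-(2-iodoethyl)-3-methyloxirane | ICC[C@@H]1O[C@@H]1C | intermediate
8 | allyl 2-methyl-2-{2-[(2S,3R)-3-methyloxiran-2-yl]ethyl}-3-oxopentanoate | CCC(=O)C(C)(CC[C@@H]1O[C@@H]1C)C(=O)OCC=C | intermediate
9 | lithium enolate of 8 (ethyl side) | [Li+].CC=C([O-])C(C)(CC[C@@H]1O[C@@H]1C)C(=O)OCC=C | intermediate (not isolated)
10 | allyl (3R,4S)-4-[(1R)-1-hydroxyethyl]-1,3-dimethyl-2-oxocyclohexane-1-carboxylate | C=CCOC(=O)C1(C)CC[C@H]([C@@H](C)O)[C@@H](C)C1=O | intermediate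
11 | allyl (3R,4S)-4-[(1R)-1-(TBSO)ethyl]-1,3-dimethyl-2-oxocyclohexane-1-carboxylate | C=CCOC(=O)C1(C)CC[C@H]([C@@H](C)O[Si](C)(C)C(C)(C)C)[C@@H](C)C1=O | intermediate
12 | (5S,6R)-5-[(1R)-1-(TBSO)ethyl]-2,6-dimethylcyclohex-2-en-1-one | CC1=CC[C@H]([C@@H](C)O[Si](C)(C)C(C)(C)C)[C@@H](C)C1=O | intermediate
13 | furan-3-carbaldehyde | O=Cc1ccoc1 | starting material
14 | lithium (5S,6R)-5-[(1R)-1-(TBSO)ethyl]-2,6-dimethylcyclohex-1-en-1-olate | [Li+].[O-]C1=C(C)CC[C@H]([C@@H](C)O[Si](C)(C)C(C)(C)C)[C@H]1C | intermediate (not isolated)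
15 | lithium aldolate of 14 with 13 | O=C1[C@](C)(C([O-])c2ccoc2)CC[C@H]([C@@H](C)O[Si](C)(C)C(C)(C)C)[C@H]1C.[Li+] | intermediate (not isolated)
16 | (2S,5S,6R)-5-[(1R)-1-(TBSO)ethyl]-2-[furan-3-yl(triethylsilyloxy)methyl]-2,6-dimethylcyclohexan-1-one | O=C1[C@](C)(C(O[Si](CC)(CC)CC)c2ccoc2)CC[C@H]([C@@H](C)O[Si](C)(C)C(C)(C)C)[C@H]1C | intermediate
17 | acetaldehyde | CC=O | starting material
18 | lithium enolate of 16 | [Li+].[O-]C1=C(C)[C@@H]([C@@H](C)O[Si](C)(C)C(C)(C)C)CC[C@@]1(C)C(O[Si](CC)(CC)CC)c1ccoc1 | intermediate (not isolated)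
19 | lithium aldolate of 18 with 17 | O=C1[C@](C)(C(O[Si](CC)(CC)CC)c2ccoc2)CC[C@H]([C@@H](C)O[Si](C)(C)C(C)(C)C)[C@@]1(C)C(C)[O-].[Li+] | intermediate (not isolated)
20 | (2S,3S,6S)-2-(1-acetoxyethyl)-3-[(1R)-1-(TBSO)ethyl]-6-[furan-3-yl(triethylsilyloxy)methyl]-2,6-dimethylcyclohexan-1-one | O=C1[C@](C)(C(O[Si](CC)(CC)CC)c2ccoc2)CC[C@H]([C@@H](C)O[Si](C)(C)C(C)(C)C)[C@@]1(C)C(C)OC(C)=O | intermediate
21 | (2S,3S,6S)-2-(1-acetoxyethyl)-3-[(1R)-1-(TBSO)ethyl]-6-[furan-3-yl(hydroxy)methyl]-2,6-dimethylcyclohexan-1-one | O=C1[C@](C)(C(O)c2ccoc2)CC[C@H]([C@@H](C)O[Si](C)(C)C(C)(C)C)[C@@]1(C)C(C)OC(C)=O | intermediate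
22 | 2-(diethoxyphosphoryl)acetic acid | OC(=O)CP(=O)(OCC)OCC | starting material
23 | phosphonoacetate of 21 | O=C1[C@](C)(C(OC(=O)CP(=O)(OCC)OCC)c2ccoc2)CC[C@H]([C@@H](C)O[Si](C)(C)C(C)(C)C)[C@@]1(C)C(C)OC(C)=O | intermediate
24 | (5R,6S,8aR)-5-(1-acetoxyethyl)-6-[(1R)-1-(TBSO)ethyl]-1-(furan-3-yl)-5,8a-dimethyl-1,5,6,7,8,8a-hexahydro-3H-isochromen-3-one | O=C1OC(c2ccoc2)[C@]3(C)CC[C@H]([C@@H](C)O[Si](C)(C)C(C)(C)C)[C@@](C)(C(C)OC(C)=O)C3=C1 | intermediate
25 | 4,4a-epoxide of 24, (4S,4aR,5S,6S,8aS) | O=C1OC(c2ccoc2)[C@]3(C)CC[C@H]([C@@H](C)O[Si](C)(C)C(C)(C)C)[C@@](C)(C(C)OC(C)=O)[C@]35O[C@H]15 | intermediate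
26 | lithium carboxylate from opening of 25 (diol) | [Li+].[O-]C(=O)[C@H]1O[C@@]12[C@](C)(C(O)c1ccoc1)CC[C@H]([C@@H](C)O[Si](C)(C)C(C)(C)C)[C@@]2(C)C(C)O | intermediate (not isolated)
27 | methyl (2S,3R,4S,5S,8S)-5-[(1R)-1-(TBSO)ethyl]-8-[furan-3-yl(hydroxy)methyl]-4-(1-hydroxyethyl)-4,8-dimethyl-1-oxaspiro[2.5]octane-2-carboxylate | COC(=O)[C@H]1O[C@@]12[C@](C)(C(O)c1ccoc1)CC[C@H]([C@@H](C)O[Si](C)(C)C(C)(C)C)[C@@]2(C)C(C)O | intermediate
28 | methyl (2S,3R,4R,5S,8R)-4-acetyl-5-[(1R)-1-(TBSO)ethyl]-8-(furan-3-carbonyl)-4,8-dimethyl-1-oxaspiro[2.5]octane-2-carboxylate | COC(=O)[C@H]1O[C@@]12[C@](C)(C(=O)c1ccoc1)CC[C@H]([C@@H](C)O[Si](C)(C)C(C)(C)C)[C@@]2(C)C(C)=O | intermediate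
29 | 1-(furan-2-yl)ethan-1-one | CC(=O)c1ccco1 | starting material
30 | 2-(furan-2-yl)propan-2-ol | CC(C)(O)c1ccco1 | intermediate
31 | 6-hydroxy-2,2-dimethyl-2H-pyran-3(6H)-one | CC1(C)OC(O)C=CC1=O | intermediate
32 | 6,6-dimethyl-2H-pyran-2,5(6H)-dione | CC1(C)OC(=O)C=CC1=O | intermediate
33 | lithium enolate of 28 (acetyl group) | [Li+].COC(=O)[C@H]1O[C@@]12[C@](C)(C(=O)c1ccoc1)CC[C@H]([C@@H](C)O[Si](C)(C)C(C)(C)C)[C@@]2(C)C([O-])=C | intermediate (not isolated)
34 | aldol adduct of 33 with 32 | COC(=O)[C@H]1O[C@@]12[C@](C)(C(=O)c1ccoc1)CC[C@H]([C@@H](C)O[Si](C)(C)C(C)(C)C)[C@@]2(C)C(=O)CC1(O)C=CC(=O)OC1(C)C | intermediate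
35 | TBS ether of the target | COC(=O)[C@H]1O[C@@]12[C@](C)(C(=O)c1ccoc1)CC[C@H]([C@@H](C)O[Si](C)(C)C(C)(C)C)[C@@]2(C)C(=O)/C=C1\C=CC(=O)OC1(C)C | intermediate
36 | methyl (2S,3R,4R,5S,8R)-4-[(2E)-2-(2,2-dimethyl-6-oxo-2H-pyran-3(6H)-ylidene)acetyl]-8-(furan-3-carbonyl)-5-[(1R)-1-hydroxyethyl]-4,8-dimethyl-1-oxaspiro[2.5]octane-2-carboxylate | COC(=O)[C@H]1O[C@@]12[C@](C)(C(=O)c1ccoc1)CC[C@H]([C@@H](C)O)[C@@]2(C)C(=O)/C=C1\C=CC(=O)OC1(C)C | target

**Count and risks**

Total step count: 22. Longest linear sequence: 18 steps (steps 2–16 and 20–22).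

Steps most likely to fail:

1. Step 6. What may go wrong: O-alkylation of the enolate (closure to a six-membered enol ether) or retro-Claisen cleavage of the β-keto ester by the newly formed alkoxide may outrun C-alkylation. Fallback: the ring bond is not made by cyclisation; the cyclohexenone is taken from the chiral pool. This fallback does not set out from a numbered compound: commercial (S)-(+)-carvone takes the place of compound 8 (compounds 1–11 are given up), and it comes back to the route at compound 12. Kinetic enolate methylation (LiN(i-Pr)2, MeI, THF, −78 °C) should give trans-6-methylcarvone, (5S,6R)-2,6-dimethyl-5-(prop-1-en-2-yl)cyclohex-2-en-1-one F1. Selective ozonolysis of the electron-rich isopropenyl group (O3, pyridine, CH2Cl2–MeOH, −78 °C; Me2S) should give (5S,6R)-5-acetyl-2,6-dimethylcyclohex-2-en-1-one F2. CBS reduction of the unconjugated methyl ketone ((S)-2-methyl-CBS-oxazaborolidine, catecholborane, toluene, −78 °C) should give (5S,6R)-5-[(1R)-1-hydroxyethyl]-2,6-dimethylcyclohex-2-en-1-one F3, and TBSCl/imidazole then gives 12.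

2. Step 13. What may go wrong: the phosphonate carbanion may fail to add to a ketone flanked by two quaternary carbons, or the adduct may suffer acetyl migration before phosphate is eliminated. Fallback: addition and elimination are separated. It sets out from compound 21 and comes back at compound 24. Acylation with bromoacetyl bromide/pyridine should give the bromoacetate of 21 F4. SmI2 (THF, −78 °C) should then bring about an intramolecular Reformatsky addition of the samarium enolate to the ring ketone, giving the β-hydroxy δ-lactone F5. Dehydration with SOCl2/pyridine can run only toward the lactone CH2, because both other neighbours of the carbinol are quaternary, and gives 24.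

3. Step 20. What may go wrong: conjugate addition of the enolate to the doubly activated alkene of the ene-dione, or retro-aldol reversal on warming. Fallback: the electrophile is used at the lactol oxidation level and the lactone carbonyl is made afterwards. It sets out from compound 31 (with enolate 33 made from 28 as before) and comes back at compound 35. Acid-catalysed exchange (MeOH, PPTS) should give 6-methoxy-2,2-dimethyl-2H-pyran-3(6H)-one F6, a simple enone to which the lithium enolate should add 1,2 to give the aldol adduct F7. Burgess dehydration then gives the dienone methyl acetal F8, mild aqueous acid (PPTS, acetone–water) the lactol F9, and TEMPO/PhI(OAc)2 oxidation of the lactol gives 35.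

Further compounds
F1 | step 6 | (5S,6R)-2,6-dimethyl-5-(prop-1-en-2-yl)cyclohex-2-en-1-one | CC1=CC[C@H](C(C)=C)[C@@H](C)C1=O
F2 | step 6 | (5S,6R)-5-acetyl-2,6-dimethylcyclohex-2-en-1-one | CC1=CC[C@H](C(C)=O)[C@@H](C)C1=O
F3 | step 6 | (5S,6R)-5-[(1R)-1-hydroxyethyl]-2,6-dimethylcyclohex-2-en-1-one | CC1=CC[C@H]([C@@H](C)O)[C@@H](C)C1=O
F4 | step 13 | bromoacetate of 21 | O=C1[C@](C)(C(OC(=O)CBr)c2ccoc2)CC[C@H]([C@@H](C)O[Si](C)(C)C(C)(C)C)[C@@]1(C)C(C)OC(C)=O
F5 | step 13 | β-hydroxy δ-lactone (4a-hydroxy-4,4a-dihydro analogue of 24) | O=C1CC2(O)[C@](C)(C(C)OC(C)=O)[C@@H]([C@@H](C)O[Si](C)(C)C(C)(C)C)CC[C@@]2(C)C(c2ccoc2)O1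
F6 | step 20 | 6-methoxy-2,2-dimethyl-2H-pyran-3(6H)-one | COC1C=CC(=O)C(C)(C)O1
F7 | step 20 | aldol adduct of 33 with F6 | COC(=O)[C@H]1O[C@@]12[C@](C)(C(=O)c1ccoc1)CC[C@H]([C@@H](C)O[Si](C)(C)C(C)(C)C)[C@@]2(C)C(=O)CC1(O)C=CC(OC)OC1(C)C
F8 | step 20 | dienone methyl acetal (6-methoxy analogue of 35) | COC(=O)[C@H]1O[C@@]12[C@](C)(C(=O)c1ccoc1)CC[C@H]([C@@H](C)O[Si](C)(C)C(C)(C)C)[C@@]2(C)C(=O)/C=C1\C=CC(OC)OC1(C)C
F9 | step 20 | dienone lactol (6-hydroxy analogue of 35) | COC(=O)[C@H]1O[C@@]12[C@](C)(C(=O)c1ccoc1)CC[C@H]([C@@H](C)O[Si](C)(C)C(C)(C)C)[C@@]2(C)C(=O)/C=C1\C=CC(O)OC1(C)C
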